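What is left over is my starting point. Monday's last reading leaves 67.6 % of substrate beside 33.5 % of product, so the balance closes, and I take one partner per substrate.

common to all: partner 1.65 M

| charge | substrate | remark | time |
|---|---|---|---|
| Wednesday's | 0.75 M | run made earlier |  |
| Monday's | 1.1 M | run made earlier |  |
| oak | 1.5 M |  | 5.0 h |
| larch | 1.5 M |  | 15 h |
| maple | 1.5 M |  | 50 h |

| run | time / h | product / % | substrate / % |
|---|---|---|---|
| Wednesday's | 0.833 | 9.2 | 91.6 |
| Wednesday's | 1.50 | 13.6 | 86.3 |
| Wednesday's | 2.50 | 19.4 | 81.7 |
| Wednesday's | 3.00 | 21.8 | 78.1 |
| Wednesday's | 4.00 | 25.5 | 72.4 |
| Wednesday's | 5.00 | 31.0 | 69.2 |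
| Monday's | 0.333 | 6.2 | 93.8 |
| Monday's | 1.00 | 12.0 | 88.7 |
| Monday's | 2.00 | 18.4 | 81.4 |
| Monday's | 2.50 | 20.7 | 78.1 |
| Monday's | 4.00 | 30.2 | 70.9 |
| Monday's | 5.00 | 33.5 | 67.6 |

(each reading ± 0.5 percentage points)

- which of these there is most of at the end, counted by the substrate in it, oak (substrate / product)
- which of these there is most of at the end, counted by the substrate in it, larch (substrate / product)
- which of these there is most of at the end, counted by the substrate in it, maple (substrate / product)
- how much there is at the end of the one of these that leads, in percent of the substrate charged: oak
- how much there is at the end of the one of these that leads, in percent of the substrate charged: larch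
- how much there is at the end of the one of these that leads, in percent of the substrate charged: maple

- what was read earlier has a scatter of 0.5 percentage points, one standard deviation

Let S be the substrate and B the unused partner, both in M. If one of each goes per turnover, B stays ahead of S by a fixed excess D, the difference of the charges. That is what I freeze.

I begin with the main step by itself, at rate κSB. Then ln(B/S) climbs in a straight line of slope κD. Between 1.00 h and 5.00 h of Monday's run I read from these two scattered readings the pace constant κ, the slope divided by D: 0.0485 M⁻¹ h⁻¹. From the full charge, this line leaves oak 71.1 % of substrate at 5.0 h.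

Next I add the quick start. Monday's first 0.333 h took 6.2 percentage points, while its last 1.00 h took 3.3 points. I cannot read the cause, but Monday's measured 67.6 % already contains this start, so I take that figure in place of the line.

Then I add the loading. The last reading falls from 69.2 % on Wednesday to 67.6 % on Monday as the charge rises. Carried straight on to oak's charge, that gives 65.8 %.

From that point I run the line with κ. My estimate for larch is 41.9 % of substrate and for maple 16.7 %, so I expect product to lead in both.

The forecast says substrate at 65.5 % for oak, substrate at 54 % for larch, and for maple, by “continued slow reaction”, product at 62 %. We part on the leader in larch.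

The flask gives substrate at 64.1 % for oak, product at 59.4 % for larch, and product at 80.6 % for maple.

    partner ⇌ dormant form (K = 4.40, k = 0.00320 s⁻¹)
    substrate + partner → product, rate k2*[substrate]^1.5*[partner] (k = 8.80 × 10⁻⁵ M⁻¹·⁵ s⁻¹)

In maple at 50.0 h, partner has a half-life of 0.060 h by the forward passing into dormant form alone, against 14 h by the step to product. The dormant form, the resting state of the partner, stands in maple at 0.360 M, against 0.0816 M of unbound partner. With κ at 0.0485 M⁻¹ h⁻¹, I had larch at 41.9 % of substrate, and it stands at 40.6 %. In the neighbour flask, maple with 0.41 M of partner, D is negative, and the line from the full charge gives 74.1 % of substrate, just above the 72.7 % that this charge of partner, the limiting reagent, allows, while that flask stands at 73.3 % of substrate with 0.435 % of its partner still unbound.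

(The runs stem from a simulated flask for substances that don't exist; noise was put on by code.)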